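**Strategy.** The C40 skeleton is cut at C7=C8 and C7'=C8' into crocetin dialdehyde and two identical C10 ring sulfones. Each cyclohexane ring is read as a Diels–Alder adduct: C2–C3–C4–C5 with the C5 methyl is (E)-penta-1,3-diene, and C1(CH3)2–C6–C7 is a 3-methylbut-2-enoate. One catalytic enantioselective [4+2] cycloaddition of the diene with the trifluoroethyl enoate forms C1–C2 and C5–C6, closes the carbocycle, fixes C5 absolutely and leaves C3=C4 as the masked cis-3,4-diol. C6 is then corrected by epimerisation, the diol is placed anti to the C5 methyl by a Woodward cis-hydroxylation, and sulfation at C4 ends the route.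

Key step: step 2

Remarks on the chemistry (assumptions):
- Ring atoms carry carotenoid numbers: C1 is the gem-dimethyl carbon, C5 bears the methyl, C6 bears the chain, C7 is the exocyclic carbon.
- The sense of induction of the oxazaborolidinium catalyst is assumed from the usual α-C–H···O binding picture for enoates and by analogy with simple acrylates, which points to the catalyst from (S)-α,α-diphenylprolinol; the antipode is equally available and is used if a pilot run shows the opposite sense.
- The target is drawn as the free bis(hydrogen sulfate); it is released from its pyridinium salt on an acidic resin within the last step and is best stored cold or as a salt.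

**Step 1**
Reactants: 1 3-methylbut-2-enoyl chloride; 2 2,2,2-trifluoroethanol
Product: 3 2,2,2-trifluoroethyl 3-methylbut-2-enoate
Conditions: pyridine (1.2 equiv), CH2Cl2, 0 °C → rt
Reagents that add atoms: none
Why: Esterification of an alcohol with an acid chloride; pyridine is preferred to a trialkylamine so that the acid chloride is not dehydrohalogenated to a vinylketene, which would lead to the deconjugated ester.

**Step 2**
Reactants: 4 (E)-penta-1,3-diene; 3 2,2,2-trifluoroethyl 3-methylbut-2-enoate
Product: 5 2,2,2-trifluoroethyl (1S,2S)-2,6,6-trimethylcyclohex-3-ene-1-carboxylate (cis)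
Conditions: (S)-3,3-diphenyl-1-(o-tolyl)tetrahydro-1H,3H-pyrrolo[1,2-c][1,3,2]oxazaborole (20 mol%), AlBr3 (16 mol%), 4 (5 equiv), CH2Cl2, −40 → 0 °C
Reagents that add atoms: none
Why: The ester carbonyl binds to the cationic boron of the AlBr3-activated oxazaborolidine, which lowers the enoate LUMO enough for a concerted, asynchronous [4+2] cycloaddition in which the diene CH2 terminus (C2) bonds to the β-carbon C1 ahead of bond formation between the methyl-bearing terminus C5 and the α-carbon C6. The closest known reactions are oxazaborolidinium-catalysed Diels–Alder additions of trifluoroethyl acrylate and crotonate to simple dienes and the AlCl3-promoted addition of this diene to 3-methylbut-2-enoyl dienophiles, so this is a known catalytic reaction applied to a more hindered enoate. The cyclohexene ring is closed intermolecularly by suprafacial union of the s-cis diene with the enoate C=C, both σ-bonds (C1–C2 and C5–C6) forming in one transition state. C6 is set by the catalyst, whose aryl groups cover one face of the bound s-trans enoate so that the diene adds to the open face; C5 is set relative to C6 by the endo transition state together with the fixed E geometry of the diene, which should give the cis (1S,2S) adduct. The step needs regio-, endo- and enantioface selectivity: the first comes from the larger HOMO coefficient at the diene CH2 terminus meeting the larger LUMO coefficient at the β-carbon (helped by sterics, the unsubstituted terminus pairing with the quaternary centre), the second from Lewis-acid-enhanced secondary overlap of the ester with the diene, and the third from the catalyst. The electron-poor trifluoroethyl ester is kept because it makes the weakly reactive β,β-disubstituted enoate more electrophilic once bound.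

**Step 3**
Reactants: 5 2,2,2-trifluoroethyl (1S,2S)-2,6,6-trimethylcyclohex-3-ene-1-carboxylate
Product: 7 methyl (1R,2S)-2,6,6-trimethylcyclohex-3-ene-1-carboxylate (trans), via cis methyl ester 6 (not isolated)
Conditions: NaOMe (1.5 equiv), MeOH, reflux; NH4Cl aq
Reagents that add atoms: sodium methoxide, [Na+].[O-]C
Why: Transesterification of the activated ester followed by enolate-mediated thermodynamic epimerisation at C6 should place the ester equatorial and trans to the C5 methyl, while C5, which is not acidic, keeps its configuration.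

**Step 4**
Reactants: 7 methyl (1R,2S)-2,6,6-trimethylcyclohex-3-ene-1-carboxylate
Product: 10 methyl (1R,2R,3S,4R)-4-acetoxy-3-hydroxy-2,6,6-trimethylcyclohexane-1-carboxylate, via trans-iodoacetate 8 (not isolated), via acetoxonium ion 9 (not isolated)
Conditions: I2 (1.05 equiv), AgOAc (2.2 equiv), AcOH, rt; then H2O (1.5 equiv), 90 °C
Reagents that add atoms: silver acetate, CC(=O)[O-].[Ag+]; water, O
Why: Woodward cis-hydroxylation: the ring mimics ring A of a 5α-steroid 2-ene, so iodine should add to the C3=C4 face away from the axial C1 methyl (the face of the C5 methyl), acetate opens the iodonium ion trans-diaxially at C3 (Fürst–Plattner), and silver-assisted displacement of iodide by the neighbouring acetate with inversion at C4 places both oxygens anti to the C5 methyl before water opens the acetoxonium ion to the axial 3-acetate.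

**Step 5**
Reactants: 10 methyl (1R,2R,3S,4R)-4-acetoxy-3-hydroxy-2,6,6-trimethylcyclohexane-1-carboxylate
Product: 11 (1R,2S,3R,4R)-4-(hydroxymethyl)-3,5,5-trimethylcyclohexane-1,2-diol
Conditions: LiAlH4, THF, 0 °C → rt; then H2O, NaOH aq
Reagents that add atoms: none
Why: Hydride reduction of the methyl ester and of the acetate (and of any regioisomeric acetate or diacetate from step 4) should converge on one triol without touching a stereocentre.

**Step 6**
Reactants: 11 (1R,2S,3R,4R)-4-(hydroxymethyl)-3,5,5-trimethylcyclohexane-1,2-diol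
Product: 12 [(3aS,4R,5R,7aR)-2,2,4,6,6-pentamethylhexahydro-1,3-benzodioxol-5-yl]methanol
Conditions: Me2C(OMe)2, PPTS (cat.), acetone, rt
Reagents that add atoms: 2,2-dimethoxypropane, COC(C)(C)OC
Why: Acid-catalysed ketal exchange (acetonide formation) is selective for the cis-vicinal C3/C4 diol, which alone can close a five-membered dioxolane, and leaves the primary C7 hydroxyl free.

**Step 7**
Reactants: 12 [(3aS,4R,5R,7aR)-2,2,4,6,6-pentamethylhexahydro-1,3-benzodioxol-5-yl]methanol
Product: 13 5-({[(3aS,4R,5R,7aR)-2,2,4,6,6-pentamethylhexahydro-1,3-benzodioxol-5-yl]methyl}sulfanyl)-1-phenyl-1H-tetrazole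
Conditions: 1-phenyl-1H-tetrazole-5-thiol, PPh3, DIAD, THF, 0 °C → rt
Reagents that add atoms: 1-phenyl-1H-tetrazole-5-thiol, Sc1nnnn1-c1ccccc1
Why: Mitsunobu thioetherification of a primary alcohol with an acidic thiol; substitution occurs at C7, which is not a stereocentre.

**Step 8**
Reactants: 13 the tetrazolyl sulfide
Product: 15 5-({[(3aS,4R,5R,7aR)-2,2,4,6,6-pentamethylhexahydro-1,3-benzodioxol-5-yl]methyl}sulfonyl)-1-phenyl-1H-tetrazole, via sulfoxide 14 (not isolated)
Conditions: (NH4)6Mo7O24·4H2O (10 mol%), 30% H2O2 aq, EtOH, 0 °C → rt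
Reagents that add atoms: hydrogen peroxide, OO
Why: Molybdate-catalysed peroxide oxidation of a sulfide to the sulfone; the ring is now saturated and the acetonide should tolerate the nearly neutral medium.

**Step 9**
Reactants: 15 the tetrazolyl sulfone (2.4 equiv); 16 crocetin dialdehyde
Product: 18 (3R,4S,5R,6R,3'R,4'S,5'R,6'R)-5,6,5',6'-tetrahydro-β,β-carotene-3,4,3',4'-tetrol 3,4:3',4'-bis(acetonide), via apo-aldehyde 17 (not isolated)
Conditions: KN(SiMe3)2 (2.3 equiv), THF, −78 °C; then 16, −78 °C → rt, dark, Ar; NH4Cl aq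
Reagents that add atoms: none
Why: Twofold Julia–Kocienski olefination (carbanion addition, Smiles rearrangement of the tetrazolyl group from sulfur to oxygen, loss of SO2 and tetrazololate) forms C7=C8 and C7'=C8', with E geometry expected from the bulky β-branched sulfone and the conjugated aldehyde, while the non-acidic C6 keeps its configuration.

**Step 10**
Reactants: 18 the bis(acetonide)
Product: 19 (3R,4S,5R,6R,3'R,4'S,5'R,6'R)-5,6,5',6'-tetrahydro-β,β-carotene-3,4,3',4'-tetrol
Conditions: 1 M HCl aq, THF/MeOH, rt, dark, Ar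
Reagents that add atoms: none
Why: Acid hydrolysis of the two cis-fused dioxolanes; the polyene has no allylic oxygen or epoxide and should withstand brief contact with dilute acid in the dark.

**Step 11**
Reactants: 19 the tetrol
Product: 21 (3R,4S,5R,6R,3'R,4'S,5'R,6'R)-3,3'-dihydroxy-5,6,5',6'-tetrahydro-β,β-carotene-4,4'-diyl bis(hydrogen sulfate), via bis(pyridinium) salt 20 (not isolated)
Conditions: SO3·pyridine (2.4 equiv), pyridine/DMF, 0 °C → rt, dark; then sulfonic acid cation-exchange resin (H+ form), MeOH/H2O, 0 °C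
Reagents that add atoms: sulfur trioxide–pyridine complex, O=S(=O)([O-])[n+]1ccccc1
Why: Sulfation with an amine–SO3 complex is expected at the equatorial C4 and C4' hydroxyls, because the axial C3 and C3' hydroxyls are 1,3-diaxial to a C1 methyl, and cation exchange then frees the hydrogen sulfate.

**Compound list**

1 | 3-methylbut-2-enoyl chloride | CC(C)=CC(Cl)=O | starting material
2 | 2,2,2-trifluoroethanol | OCC(F)(F)F | starting material
3 | 2,2,2-trifluoroethyl 3-methylbut-2-enoate | CC(C)=CC(=O)OCC(F)(F)F | intermediate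
4 | (E)-penta-1,3-diene | C/C=C/C=C | starting material
5 | 2,2,2-trifluoroethyl (1S,2S)-2,6,6-trimethylcyclohex-3-ene-1-carboxylate (cis) | O=C(OCC(F)(F)F)[C@H]1[C@@H](C)C=CCC1(C)C | intermediate
6 | methyl (1S,2S)-2,6,6-trimethylcyclohex-3-ene-1-carboxylate (cis) | COC(=O)[C@H]1[C@@H](C)C=CCC1(C)C | intermediate (not isolated)
7 | methyl (1R,2S)-2,6,6-trimethylcyclohex-3-ene-1-carboxylate (trans) | COC(=O)[C@@H]1[C@@H](C)C=CCC1(C)C | intermediate
8 | methyl (1R,2R,3R,4R)-4-acetoxy-3-iodo-2,6,6-trimethylcyclohexane-1-carboxylate (iodine on the face of the C5 methyl, acetate opposite) | COC(=O)[C@@H]1[C@@H](C)[C@@H](I)[C@H](OC(C)=O)CC1(C)C | intermediate (not isolated)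
9 | cis-fused 2-methyl-1,3-dioxolan-2-ylium (acetoxonium) ion across C3/C4 of the methyl ester, both oxygens anti to the C5 methyl | COC(=O)[C@@H]1[C@@H](C)[C@@H]2OC(C)=[O+][C@@H]2CC1(C)C | intermediate (not isolated)
10 | methyl (1R,2R,3S,4R)-4-acetoxy-3-hydroxy-2,6,6-trimethylcyclohexane-1-carboxylate | COC(=O)[C@@H]1[C@@H](C)[C@H](O)[C@H](OC(C)=O)CC1(C)C | intermediate
11 | (1R,2S,3R,4R)-4-(hydroxymethyl)-3,5,5-trimethylcyclohexane-1,2-diol | OC[C@@H]1[C@@H](C)[C@H](O)[C@H](O)CC1(C)C | intermediate
12 | [(3aS,4R,5R,7aR)-2,2,4,6,6-pentamethylhexahydro-1,3-benzodioxol-5-yl]methanol | OC[C@@H]1[C@@H](C)[C@@H]2OC(C)(C)O[C@@H]2CC1(C)C | intermediate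
13 | 5-({[(3aS,4R,5R,7aR)-2,2,4,6,6-pentamethylhexahydro-1,3-benzodioxol-5-yl]methyl}sulfanyl)-1-phenyl-1H-tetrazole | C(Sc1nnnn1-c1ccccc1)[C@@H]1[C@@H](C)[C@@H]2OC(C)(C)O[C@@H]2CC1(C)C | intermediate
14 | corresponding sulfoxide (mixture of epimers at sulfur) | O=S(C[C@@H]1[C@@H](C)[C@@H]2OC(C)(C)O[C@@H]2CC1(C)C)c1nnnn1-c1ccccc1 | intermediate (not isolated)
15 | 5-({[(3aS,4R,5R,7aR)-2,2,4,6,6-pentamethylhexahydro-1,3-benzodioxol-5-yl]methyl}sulfonyl)-1-phenyl-1H-tetrazole | O=S(=O)(C[C@@H]1[C@@H](C)[C@@H]2OC(C)(C)O[C@@H]2CC1(C)C)c1nnnn1-c1ccccc1 | intermediate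
16 | crocetin dialdehyde, (2E,4E,6E,8E,10E,12E,14E)-2,6,11,15-tetramethylhexadeca-2,4,6,8,10,12,14-heptaenedial | O=C/C(C)=C/C=C/C(C)=C/C=C/C=C(C)/C=C/C=C(C)/C=O | starting material
17 | all-E C30 apo-aldehyde: one end olefinated with the ring acetonide, the other end still CHO | O=C/C(C)=C/C=C/C(C)=C/C=C/C=C(C)/C=C/C=C(C)/C=C/[C@@H]1[C@@H](C)[C@@H]2OC(C)(C)O[C@@H]2CC1(C)C | intermediate (not isolated)
18 | (3R,4S,5R,6R,3'R,4'S,5'R,6'R)-5,6,5',6'-tetrahydro-β,β-carotene-3,4,3',4'-tetrol 3,4:3',4'-bis(acetonide) | CC(/C=C/C=C(C)/C=C/[C@@H]1[C@@H](C)[C@@H]2OC(C)(C)O[C@@H]2CC1(C)C)=C\C=C\C=C(C)\C=C\C=C(C)\C=C\[C@@H]1[C@@H](C)[C@@H]2OC(C)(C)O[C@@H]2CC1(C)C | intermediate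
19 | (3R,4S,5R,6R,3'R,4'S,5'R,6'R)-5,6,5',6'-tetrahydro-β,β-carotene-3,4,3',4'-tetrol | CC(/C=C/C=C(C)/C=C/[C@@H]1[C@@H](C)[C@H](O)[C@H](O)CC1(C)C)=C\C=C\C=C(C)\C=C\C=C(C)\C=C\[C@@H]1[C@@H](C)[C@H](O)[C@H](O)CC1(C)C | intermediate
20 | bis(pyridinium) salt of the 4,4'-disulfate | CC(/C=C/C=C(C)/C=C/[C@@H]1[C@@H](C)[C@H](OS(=O)(=O)[O-])[C@H](O)CC1(C)C)=C\C=C\C=C(C)\C=C\C=C(C)\C=C\[C@@H]1[C@@H](C)[C@H](OS(=O)(=O)[O-])[C@H](O)CC1(C)C.c1cc[nH+]cc1.c1cc[nH+]cc1 | intermediate (not isolated)
21 | (3R,4S,5R,6R,3'R,4'S,5'R,6'R)-3,3'-dihydroxy-5,6,5',6'-tetrahydro-β,β-carotene-4,4'-diyl bis(hydrogen sulfate) | CC(/C=C/C=C(C)/C=C/[C@@H]1[C@@H](C)[C@H](OS(=O)(=O)O)[C@H](O)CC1(C)C)=C\C=C\C=C(C)\C=C\C=C(C)\C=C\[C@@H]1[C@@H](C)[C@H](OS(=O)(=O)O)[C@H](O)CC1(C)C | target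

**Step count.** Total: 11 steps. Longest linear sequence: 11 steps (1 to 21); the only other building block, 16, is purchased.

**Steps most likely to fail**

Step 2. The β,β-disubstituted enoate may react too slowly, the diene may oligomerise under the strong Lewis acid, or enantioface and endo control may be incomplete. An exo adduct would become the antipode of 7 after epimerisation, so it has to be removed before step 3. Fallback: setting out from 4, the AlCl3-promoted cycloaddition with commercial methyl 3-methylbut-2-enoate (CH2Cl2, 0 °C → rt), which is the established racemic way to this ring system, should give racemic cis-rich methyl 2,6,6-trimethylcyclohex-3-ene-1-carboxylate F1. Equilibration with NaOMe in MeOH gives the racemic trans ester F2. Preparative chromatography on a chiral stationary phase (cellulose carbamate phase, supercritical CO2/MeOH) then separates the (1R,2S) enantiomer, which is 7, where the route is rejoined.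

Step 4. The facial sense of the iodo-acetoxylation may be governed by the C5 methyl instead of the axial C1 methyl, so that the oxygens end up syn to the C5 methyl. Fallback: setting out from 7, the electrophile would in that case prefer the face anti to the C5 methyl, and a concerted suprafacial osmylation (OsO4 cat., N-methylmorpholine N-oxide, acetone/H2O) should deliver both oxygens directly to that face. This gives methyl (1R,2R,3S,4R)-3,4-dihydroxy-2,6,6-trimethylcyclohexane-1-carboxylate F3, and LiAlH4 reduction of it returns to triol 11.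

Step 11. Sulfation may be insufficiently selective between the C4 and C3 hydroxyls, or may go on to over-sulfation. Fallback: setting out from 19, MeC(OMe)3 with PPTS (CH2Cl2, rt) should give the bis(cyclic methyl orthoacetate) F4. Dilute aqueous AcOH opens each orthoester to the axial ester, giving the 3,3'-di-O-acetate F5 with only the C4 and C4' hydroxyls free. SO3·pyridine then gives the bis(pyridinium) 3,3'-di-O-acetyl 4,4'-disulfate F6. K2CO3 in MeOH removes the acetates (sulfate monoesters are stable to base) to give the dipotassium salt F7 of the target, and the acidic resin treatment of step 11 returns 21.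

**Further compounds**

F1 | step 2 | racemic methyl (1S,2S)-2,6,6-trimethylcyclohex-3-ene-1-carboxylate (cis; one enantiomer drawn) | COC(=O)[C@H]1[C@@H](C)C=CCC1(C)C
F2 | step 2 | racemic methyl (1R,2S)-2,6,6-trimethylcyclohex-3-ene-1-carboxylate (trans; one enantiomer drawn) | COC(=O)[C@@H]1[C@@H](C)C=CCC1(C)C
F3 | step 4 | methyl (1R,2R,3S,4R)-3,4-dihydroxy-2,6,6-trimethylcyclohexane-1-carboxylate | COC(=O)[C@@H]1[C@@H](C)[C@H](O)[C@H](O)CC1(C)C
F4 | step 11 | 3,4:3',4'-bis(cyclic methyl orthoacetate) of tetrol 19 (orthoester carbons as a mixture) | CC(/C=C/C=C(C)/C=C/[C@@H]1[C@@H](C)[C@@H]2OC(C)(OC)O[C@@H]2CC1(C)C)=C\C=C\C=C(C)\C=C\C=C(C)\C=C\[C@@H]1[C@@H](C)[C@@H]2OC(C)(OC)O[C@@H]2CC1(C)C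
F5 | step 11 | 3,3'-di-O-acetate of tetrol 19 | CC(/C=C/C=C(C)/C=C/[C@@H]1[C@@H](C)[C@H](O)[C@H](OC(C)=O)CC1(C)C)=C\C=C\C=C(C)\C=C\C=C(C)\C=C\[C@@H]1[C@@H](C)[C@H](O)[C@H](OC(C)=O)CC1(C)C
F6 | step 11 | bis(pyridinium) 3,3'-di-O-acetyl 4,4'-disulfate | CC(/C=C/C=C(C)/C=C/[C@@H]1[C@@H](C)[C@H](OS(=O)(=O)[O-])[C@H](OC(C)=O)CC1(C)C)=C\C=C\C=C(C)\C=C\C=C(C)\C=C\[C@@H]1[C@@H](C)[C@H](OS(=O)(=O)[O-])[C@H](OC(C)=O)CC1(C)C.c1cc[nH+]cc1.c1cc[nH+]cc1
F7 | step 11 | dipotassium salt of 21 | CC(/C=C/C=C(C)/C=C/[C@@H]1[C@@H](C)[C@H](OS(=O)(=O)[O-])[C@H](O)CC1(C)C)=C\C=C\C=C(C)\C=C\C=C(C)\C=C\[C@@H]1[C@@H](C)[C@H](OS(=O)(=O)[O-])[C@H](O)CC1(C)C.[K+].[K+]
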